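If target and isomer of the product can pass into each other, what counts in a long flask is how long that passage takes against the time of the flask, and two chemists at the board dispute that "if".

| flask | starting material | coupling partner | catalyst | temperature | remark | time |
|---|---|---|---|---|---|---|
| theta | 1.5 M | 1.35 M | 1 mM | 25 °C | run made earlier |  |
| cedar | 1.5 M | 1.35 M | 1.5 mM |  | at 25 °C until 5.0 h, from then on at 85 °C | 15 h |
| maple | 1.5 M | 0.600 M | 1.5 mM |  | at 25 °C throughout | 15 h |

theta run (percent of the starting material charged)

| time / h | target / % | isomer of the product / % |
|---|---|---|
| 0.250 | 5.3 | 1.9 |
| 0.833 | 12.5 | 6.7 |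
| 1.33 | 16.1 | 9.2 |
| 2.50 | 19.9 | 14.5 |
| 3.00 | 20.7 | 16.4 |
| 4.00 | 20.5 | 20.6 |
| 5.00 | 19.9 | 23.6 |

(scatter of a reading: 0.5 percentage points)

- the earlier runs do not show what temperature does; that part of a forecast is a guess
- no earlier run changes the charge of catalyst; that part of a forecast is a guess

1. the flask that ends with the higher share of target in all that became target or isomer of the product or over-reaction product, or "neither" when 2 percentage points or less lies between them (cedar / maple / neither)
2. share of target in all that became target or isomer of the product or over-reaction product, cedar
3. share of target in all that became target or isomer of the product or over-reaction product, maple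

The first chemist holds that isomer comes from starting material, while target is lost to over-reaction product by reacting with coupling partner. For her, partner is the danger: cedar carries 0.900 of partner per part of starting material, and it is heated, whereas maple carries 0.400, so she expects maple to keep more target.

The second chemist looks at theta after its peak. From 3.00 h to 5.00 h target reads 20.7 % and then 19.9 %, while isomer gains 7.2 percentage points. He supposes that this gain passes through target, and so defines the exchange time, the stock of target divided by the isomer gained per hour: 5.75 h, a reading with its scatter. He guesses that catalyst carries the passage, which makes it 3.83 h at the charge of cedar and maple.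

Maple then lasts 3.92 exchange times at 25 °C, because 3.83 h is shorter than 15 h. He therefore expects kinetic control to give way to thermodynamic control, with maple's share sliding well below theta's last 45.7 %, whatever its partner. Cedar spends 1.30 exchange times at 25 °C before the heat. What heat does to the split is a guess, but he bets on cedar.

The forecast sides with the first chemist: maple ends higher, with cedar at 10 % (4 % to 19 %) and maple at 14 % (9 % to 21 %), since “the hot stage drives everything to completion”.

Cedar ends at 43.4 % and maple at 25.5 %, so cedar holds the higher share.

    starting material + coupling partner ⇌ target (K = 0.590 M⁻¹, k = 0.170 M⁻¹ h⁻¹, Ea = 60.0 kJ mol⁻¹, ΔH = 23.0 kJ mol⁻¹)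
    starting material + coupling partner ⇌ isomer of the product (K = 1.90 M⁻¹, k = 0.0590 M⁻¹ h⁻¹, Ea = 71.0 kJ mol⁻¹, ΔH = −36.0 kJ mol⁻¹)
    target + catalyst ⇌ isomer of the product + catalyst, rate k3*[catalyst]*[target] forward; the back reaction follows from the equilibrium constant (k = 110 M⁻¹ h⁻¹, Ea = 49.0 kJ mol⁻¹)
    coupling partner + catalyst + target → catalyst + over-reaction product (k = 11.0 M⁻² h⁻¹, Ea = 42.0 kJ mol⁻¹)
    (constants at 25 °C)

In cedar, isomer stood at 25.5 % at 5.00 h, the change of temperature, and at 2.36 % at 7.50 h, while target stood at 18.1 % at 5.00 h and at 39.5 % at 7.50 h. The exchange time read from theta books isomer's gain as passing through target, though the equations above also make isomer directly, so it stays an estimate; on it, maple's 15 h are 3.92 exchange times, and staying until 150 h takes maple's share from 25.5 % to 21.3 %. The first chemist's route has its region in the neighbour of cedar charged with 1.53 of partner per part of starting material, where over-reaction product reaches 58.0 % and the share falls to 23.3 %.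

All runs were generated by integration with constants of no real substance.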